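**Retrosynthetic overview**
1. Target ⇒ (acetylation, desilylation, SN2 chlorination at C6, O/H addition to one ring face) ⇒ the exocyclic (Z)-enol ether 18, in which C6=C7 sits at the enol ether oxidation level.
2. 18 ⇒ carbonyl alkylidenation across C6=C7, joining the eight-membered lactone 10 (O, C7–C15) to the gem-dibromide 16 (C1–C6).
3. Enabling feature: C7 is the only oxocene ring atom bonded both to the ring oxygen and to a plain CH2 (C8). It can therefore be raised to a lactone carbonyl, and the syn C6–Cl/C7–O pair is latent in a (Z)-C6=C7 enol ether whose top face is blocked by C13-Et and O9.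
4. 10 ⇒ RCM (C11=C12) of the ester of (R)-pent-1-en-3-ol with acid 6. C7–C11 with the trans C9/C10 diol corresponds to C1–C5 with C3/C4 of 2-deoxy-D-glucose, released by reductive pyranose opening.
5. Ring order: pyranose (bought, opened in step 4), then the oxocene (step 8, before the key step), then a transient spiro-epoxide (step 15).

Key step: step 14

Remark: locants follow acetogenin numbering (C1 = terminal alkyne carbon, ring = O plus C7–C13, C14–C15 = ethyl). TBS = tert-butyldimethylsilyl, TIPS = triisopropylsilyl.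

**Step 1**
Reactants: 1 2-deoxy-D-glucose
Product: 2 methyl 2-deoxy-D-arabino-hexopyranoside (anomer mixture)
Conditions: MeOH, AcCl (cat.), reflux
Reagents that add atoms: methanol, CO
Why: Fischer glycosidation under thermodynamic control should give the pyranosides; the anomer mixture does not matter because C1 becomes sp2 in step 4.

**Step 2**
Reactants: 2 methyl 2-deoxy-D-arabino-hexopyranoside
Product: 3 methyl 2,6-dideoxy-6-iodo-D-arabino-hexopyranoside
Conditions: I2, PPh3, imidazole, THF, 60 °C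
Reagents that add atoms: iodine, II
Why: Garegg–Samuelsson iodination (SN2 on the alkoxyphosphonium salt) should select the only primary hydroxyl and leave the C3/C4 stereocentres untouched.

**Step 3**
Reactants: 3 methyl 2,6-dideoxy-6-iodo-D-arabino-hexopyranoside
Product: 4 methyl 3,4-bis-O-TBS-2,6-dideoxy-6-iodo-D-arabino-hexopyranoside
Conditions: TBSOTf, 2,6-lutidine, CH2Cl2, 0 °C
Reagents that add atoms: tert-butyldimethylsilyl triflate, CC(C)(C)[Si](C)(C)OS(=O)(=O)C(F)(F)F
Why: Silyl ether formation installs carbonyl-free protection, needed because acetates would not survive the titanium alkylidene (step 14) or DIBAL-H (step 15).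

**Step 4**
Reactants: 4 methyl 3,4-bis-O-TBS-2,6-dideoxy-6-iodo-D-arabino-hexopyranoside
Product: 5 (3R,4R)-3,4-bis(TBSO)hex-5-enal
Conditions: Zn (activated), THF/H2O 9:1, sonication, 40 °C
Reagents that add atoms: none
Why: In the Bernet–Vasella fragmentation zinc inserts into C–I, the ring oxygen is expelled to give the C5=C6 vinyl group, and the hemiacetal collapses to the aldehyde; sugar C3/C4 are carried over unchanged as C9/C10.

**Step 5**
Reactants: 5 (3R,4R)-3,4-bis(TBSO)hex-5-enal
Product: 6 (3R,4R)-3,4-bis(TBSO)hex-5-enoic acid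
Conditions: NaClO2, NaH2PO4, 2-methylbut-2-ene, t-BuOH/H2O, 0 °C→rt
Reagents that add atoms: sodium chlorite, [Na+].[O-]Cl=O
Why: Pinnick oxidation is mild enough for a β-silyloxy aldehyde, and the scavenger protects the vinyl group from HOCl.

**Step 6**
Reactants: 7 (R)-1,2-epoxybutane
Product: 8 (R)-pent-1-en-3-ol
Conditions: Me3S+ I−, n-BuLi, THF, −10 °C→rt
Reagents that add atoms: trimethylsulfonium iodide, C[S+](C)C.[I-]
Why: Dimethylsulfonium methylide opens the epoxide at CH2 and base-induced loss of Me2S gives the alkene (one-carbon epoxide-to-allylic-alcohol homologation); the bought stereocentre (future C13) is not touched.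

**Step 7**
Reactants: 6 (3R,4R)-3,4-bis(TBSO)hex-5-enoic acid; 8 (R)-pent-1-en-3-ol
Product: 9 (R)-pent-1-en-3-yl (3R,4R)-3,4-bis(TBSO)hex-5-enoate
Conditions: EDC·HCl, DMAP, CH2Cl2, 0 °C→rt
Reagents that add atoms: none
Why: Steglich-type esterification forms the future ring C7–O–C13 link by acyl transfer, so the C13–O bond is never broken and its configuration is retained.

**Step 8**
Reactants: 9 (R)-pent-1-en-3-yl (3R,4R)-3,4-bis(TBSO)hex-5-enoate
Product: 10 (4R,5R,6Z,8R)-4,5-bis(TBSO)-8-ethyl-3,4,5,8-tetrahydro-2H-oxocin-2-one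
Conditions: Grubbs II (10 mol %), CH2Cl2 (1 mM), reflux
Reagents that add atoms: none
Why: Ring-closing metathesis of the two vinyl groups should close the eight-membered lactone, helped by the gauche preference of the vicinal C9/C10 oxygens; the ring size enforces the Z C11=C12 bond.

**Step 9**
Reactants: 11 (triisopropylsilyl)acetylene
Product: 12 3-(triisopropylsilyl)prop-2-ynal
Conditions: n-BuLi, THF, −78 °C; DMF; aq HCl
Reagents that add atoms: N,N-dimethylformamide, CN(C)C=O
Why: Formylation of the lithium acetylide with DMF is a standard route to silyl propynals.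

**Step 10**
Reactants: 12 3-(triisopropylsilyl)prop-2-ynal
Product: 13 ethyl (E)-5-(triisopropylsilyl)pent-2-en-4-ynoate
Conditions: (EtO)2P(O)CH2CO2Et, NaH, THF, 0 °C
Reagents that add atoms: triethyl phosphonoacetate, CCOC(=O)CP(=O)(OCC)OCC
Why: The Horner–Wadsworth–Emmons reaction of a stabilised phosphonate with an unhindered aldehyde should set the E C3=C4 bond.

**Step 11**
Reactants: 13 ethyl (E)-5-(triisopropylsilyl)pent-2-en-4-ynoate
Product: 14 (E)-5-(triisopropylsilyl)pent-2-en-4-yn-1-ol
Conditions: DIBAL-H, CH2Cl2, −78 °C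
Reagents that add atoms: none
Why: 1,2-Reduction of the enoate with DIBAL-H gives the allylic alcohol without touching the conjugated enyne.

**Step 12**
Reactants: 14 (E)-5-(triisopropylsilyl)pent-2-en-4-yn-1-ol
Product: 15 (E)-5-bromo-1-(triisopropylsilyl)pent-3-en-1-yne
Conditions: CBr4, PPh3, CH2Cl2, 0 °C
Reagents that add atoms: carbon tetrabromide, BrC(Br)(Br)Br
Why: Appel bromination of a primary allylic alcohol proceeds by direct SN2 and should preserve the alkene position and geometry.

**Step 13**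
Reactants: 15 (E)-5-bromo-1-(triisopropylsilyl)pent-3-en-1-yne
Product: 16 (E)-6,6-dibromo-1-(triisopropylsilyl)hex-3-en-1-yne
Conditions: CH2Br2, LDA, THF, −95 °C; then 15, DMPU, −95→−40 °C
Reagents that add atoms: dibromomethane, BrCBr
Why: Alkylation of dibromomethyllithium by SN2 at the primary allylic bromide introduces C6 as a CHBr2 group and avoids the isomerisation-prone β,γ-unsaturated aldehyde.

**Step 14**
Reactants: 10 (4R,5R,6Z,8R)-4,5-bis(TBSO)-8-ethyl-3,4,5,8-tetrahydro-2H-oxocin-2-one; 16 (E)-6,6-dibromo-1-(triisopropylsilyl)hex-3-en-1-yne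
Product: 18 (2Z,4R,5R,6Z,8R)-4,5-bis(TBSO)-8-ethyl-2-[(3E)-6-(triisopropylsilyl)hex-3-en-5-yn-1-ylidene]-3,4,5,8-tetrahydro-2H-oxocine, via geminal dizinc reagent 17 (not isolated)
Conditions: TiCl4, TMEDA, Zn, PbCl2 (cat.), THF, 0→25 °C; then 10 + 16, 25 °C; Et3N, aq K2CO3
Reagents that add atoms: none
Why: Lead-catalysed zinc insertion turns 16 into the geminal dizinc species 17, which the low-valent Ti/TMEDA system converts into a titanium alkylidene; this adds to the lactone C7=O and the oxatitanacyclobutane cycloreverts to the C6=C7 enol ether and a Ti=O species (Takai–Utimoto alkylidenation of esters and lactones is the closest known reaction type). No ring is closed: the preformed oxocene is kept and the complete C15 skeleton is assembled in this one operation. The only new stereo-element is the C6=C7 geometry, where C5 should end up cis to the ring oxygen (Z) because in the metallacycle it avoids the C8 branch, and Z is also the isomer free of A(1,3) strain with C8H2. This geometry carries the relative configuration of C6 and C7, since two additions to the same ring face (step 15) and one inversion (step 16) turn it into the syn C6–Cl/C7–O pair. The step needs chemoselectivity for the single C=O over the ring Z-alkene, the E-enyne and the allylic C13–O bond; this is secured by silyl rather than acyl groups on O9/O10, the TIPS cap on the alkyne, TMEDA buffering of the Lewis acid, and the inertness of 1,2-disubstituted alkenes to the alkylidene at 25 °C.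

**Step 15**
Reactants: 18 (2Z,4R,5R,6Z,8R)-4,5-bis(TBSO)-8-ethyl-2-[(3E)-6-(triisopropylsilyl)hex-3-en-5-yn-1-ylidene]-3,4,5,8-tetrahydro-2H-oxocine
Product: 20 (6S,7R,9R,10R,13R)-alcohol (1S,3E)-1-[(2R,4R,5R,6Z,8R)-4,5-bis(TBSO)-8-ethyl-3,4,5,8-tetrahydro-2H-oxocin-2-yl]-6-(triisopropylsilyl)hex-3-en-5-yn-1-ol, via spiro-epoxide 19 (not isolated)
Conditions: DMDO, CH2Cl2, −78 °C; then DIBAL-H, CH2Cl2, −78 °C; Rochelle salt
Reagents that add atoms: dimethyldioxirane, CC1(C)OO1
Why: Enol ether epoxidation followed by reductive opening: DMDO picks the electron-rich enol ether and should attack the face opposite C13-Et and O9-TBS (sets C6), then DIBAL-H ionises the C7–O epoxide bond and delivers hydride to the oxocarbenium ion from the same open face (sets C7 cis to C13), giving net syn O/H addition.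

**Step 16**
Reactants: 20 (6S,7R,9R,10R,13R)-alcohol
Product: 21 (6R,7R,9R,10R,13R)-chloride (2R,4R,5R,6Z,8R)-4,5-bis(TBSO)-2-[(1R,3E)-1-chloro-6-(triisopropylsilyl)hex-3-en-5-yn-1-yl]-8-ethyl-3,4,5,8-tetrahydro-2H-oxocine
Conditions: CCl4, P(n-Oct)3, toluene, 70 °C
Reagents that add atoms: carbon tetrachloride, ClC(Cl)(Cl)Cl
Why: Appel-type deoxychlorination under neutral conditions replaces the C6 oxyphosphonium group by chloride in an SN2 step, inverting 6S to 6R to give the syn Cl/O relationship.

**Step 17**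
Reactants: 21 (6R,7R,9R,10R,13R)-chloride
Product: 22 (2R,4R,5R,6Z,8R)-2-[(1R,3E)-1-chlorohex-3-en-5-yn-1-yl]-8-ethyl-3,4,5,8-tetrahydro-2H-oxocine-4,5-diol
Conditions: TBAF/AcOH (1:1), THF, 0 °C→rt
Reagents that add atoms: none
Why: Fluoride desilylation removes both TBS ethers and the alkynyl TIPS group at once; the acetic acid buffer suppresses E2 loss of HCl across C5–C6.

**Step 18**
Reactants: 22 (2R,4R,5R,6Z,8R)-2-[(1R,3E)-1-chlorohex-3-en-5-yn-1-yl]-8-ethyl-3,4,5,8-tetrahydro-2H-oxocine-4,5-diol
Product: 23 target, (2R,4R,5R,6Z,8R)-2-[(1R,3E)-1-chlorohex-3-en-5-yn-1-yl]-8-ethyl-3,4,5,8-tetrahydro-2H-oxocine-4,5-diyl diacetate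
Conditions: Ac2O, pyridine, DMAP (cat.), CH2Cl2, 0 °C→rt
Reagents that add atoms: acetic anhydride, CC(=O)OC(C)=O
Why: DMAP-catalysed acetylation of the two secondary alcohols touches no stereocentre and completes the target.

**Compound list**
1 | 2-deoxy-D-glucose (pyranose form) | OC[C@H]1OC(O)C[C@@H](O)[C@@H]1O | starting material
2 | methyl 2-deoxy-D-arabino-hexopyranoside (anomer mixture) | OC[C@H]1OC(OC)C[C@@H](O)[C@@H]1O | intermediate
3 | methyl 2,6-dideoxy-6-iodo-D-arabino-hexopyranoside | IC[C@H]1OC(OC)C[C@@H](O)[C@@H]1O | intermediate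
4 | methyl 3,4-bis-O-TBS-2,6-dideoxy-6-iodo-D-arabino-hexopyranoside | IC[C@H]1OC(OC)C[C@@H](O[Si](C)(C)C(C)(C)C)[C@@H]1O[Si](C)(C)C(C)(C)C | intermediate
5 | (3R,4R)-3,4-bis(TBSO)hex-5-enal | O=CC[C@@H](O[Si](C)(C)C(C)(C)C)[C@H](O[Si](C)(C)C(C)(C)C)C=C | intermediate
6 | (3R,4R)-3,4-bis(TBSO)hex-5-enoic acid | OC(=O)C[C@@H](O[Si](C)(C)C(C)(C)C)[C@H](O[Si](C)(C)C(C)(C)C)C=C | intermediate
7 | (R)-1,2-epoxybutane | CC[C@@H]1CO1 | starting material
8 | (R)-pent-1-en-3-ol | C=C[C@@H](CC)O | intermediate
9 | (R)-pent-1-en-3-yl (3R,4R)-3,4-bis(TBSO)hex-5-enoate | C=C[C@@H](CC)OC(=O)C[C@@H](O[Si](C)(C)C(C)(C)C)[C@H](O[Si](C)(C)C(C)(C)C)C=C | intermediate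
10 | (4R,5R,6Z,8R)-4,5-bis(TBSO)-8-ethyl-3,4,5,8-tetrahydro-2H-oxocin-2-one | O=C1C[C@@H](O[Si](C)(C)C(C)(C)C)[C@H](O[Si](C)(C)C(C)(C)C)/C=C\[C@@H](CC)O1 | intermediate
11 | (triisopropylsilyl)acetylene | C#C[Si](C(C)C)(C(C)C)C(C)C | starting material
12 | 3-(triisopropylsilyl)prop-2-ynal | O=CC#C[Si](C(C)C)(C(C)C)C(C)C | intermediate
13 | ethyl (E)-5-(triisopropylsilyl)pent-2-en-4-ynoate | CCOC(=O)/C=C/C#C[Si](C(C)C)(C(C)C)C(C)C | intermediate
14 | (E)-5-(triisopropylsilyl)pent-2-en-4-yn-1-ol | OC/C=C/C#C[Si](C(C)C)(C(C)C)C(C)C | intermediate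
15 | (E)-5-bromo-1-(triisopropylsilyl)pent-3-en-1-yne | BrC/C=C/C#C[Si](C(C)C)(C(C)C)C(C)C | intermediate
16 | (E)-6,6-dibromo-1-(triisopropylsilyl)hex-3-en-1-yne | BrC(Br)C/C=C/C#C[Si](C(C)C)(C(C)C)C(C)C | intermediate
17 | geminal dizinc reagent, (E)-6,6-bis(bromozincio)-1-(triisopropylsilyl)hex-3-en-1-yne (not isolated) | Br[Zn]C([Zn]Br)C/C=C/C#C[Si](C(C)C)(C(C)C)C(C)C | intermediate
18 | (Z)-exocyclic enol ether (C5 cis to the ring oxygen; 9R,10R,13R; 3E,11Z) | CC(C)[Si](C(C)C)(C(C)C)C#C/C=C/C/C=C1/C[C@@H](O[Si](C)(C)C(C)(C)C)[C@H](O[Si](C)(C)C(C)(C)C)/C=C\[C@@H](CC)O1 | intermediate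
19 | C6–C7 spiro-epoxide, epoxide oxygen on the ring face opposite to the C13 ethyl group (not isolated) | CC(C)[Si](C(C)C)(C(C)C)C#C/C=C/C[C@@H]1O[C@@]12C[C@@H](O[Si](C)(C)C(C)(C)C)[C@H](O[Si](C)(C)C(C)(C)C)/C=C\[C@@H](CC)O2 | intermediate
20 | (6S,7R,9R,10R,13R)-alcohol | CC(C)[Si](C(C)C)(C(C)C)C#C/C=C/C[C@H](O)[C@H]1C[C@@H](O[Si](C)(C)C(C)(C)C)[C@H](O[Si](C)(C)C(C)(C)C)/C=C\[C@@H](CC)O1 | intermediate
21 | (6R,7R,9R,10R,13R)-chloride, bis-TBS ether, TIPS alkyne | CC(C)[Si](C(C)C)(C(C)C)C#C/C=C/C[C@@H](Cl)[C@H]1C[C@@H](O[Si](C)(C)C(C)(C)C)[C@H](O[Si](C)(C)C(C)(C)C)/C=C\[C@@H](CC)O1 | intermediate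
22 | (6R,7R,9R,10R,13R)-chloro diol with free enyne | C#C/C=C/C[C@@H](Cl)[C@H]1C[C@@H](O)[C@H](O)/C=C\[C@@H](CC)O1 | intermediate
23 | target diacetate | C#C/C=C/C[C@@H](Cl)[C@H]1C[C@@H](OC(C)=O)[C@H](OC(C)=O)/C=C\[C@@H](CC)O1 | target

**Total step count:** 18.
**Longest linear sequence:** 12 steps (1–5, 7, 8, 14–18, from 2-deoxy-D-glucose).

**Steps most likely to fail**

- **Step 14.** Low-valent titanium may reductively cleave the allylic C13–O bond or bind the enyne. Attack on the hindered medium-ring carbonyl may be slow, and the enol ether may hydrolyse or shift into the ring on work-up.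
  - Fallback (sulfone-based lactone olefination instead of a metal alkylidene): it sets out from 15 and 10.
  - Lithiated 2-(methylsulfonyl)-1,3-benzothiazole is alkylated with 15 to give the benzothiazolyl sulfone F1.
  - The lithium anion of F1 (LiHMDS, THF, −78 °C) is added to lactone 10 to give the hemiketal adduct F2.
  - DBU then triggers the Smiles rearrangement and elimination (modified Julia olefination of a lactone). After separation of the alkene isomers the route is rejoined at 18.

- **Step 15.** Facial selectivity of the epoxidation on the flexible eight-membered ring may be poor, which would scramble C6.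
  - Fallback (set C6 by chelation instead of by alkene face): it sets out from 20 obtained as a C6 epimer mixture.
  - Buffered Dess–Martin oxidation gives the α-alkoxy ketone F3.
  - Zn(BH4)2 in Et2O at −78 °C reduces F3 through the chelate with the ring oxygen to the anti (6S) alcohol, coming back to the route at 20.

- **Step 8.** Oligomerisation may outrun ring closure, because the ester must leave its preferred s-trans rotamer and both alkenes are hindered allylic ones.
  - Fallback (change the order of union and ring closure): it sets out from 9.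
  - Ester 9 is alkylidenated with 16 under the conditions of step 14 to give the acyclic (Z)-enol ether F4.
  - F4 has no rotamer penalty. Ring-closing metathesis of its two vinyl groups bypasses 10 and comes back to the route at 18.

**Further compounds**
F1 | step 14 | 2-{[(3E)-6-(triisopropylsilyl)hex-3-en-5-yn-1-yl]sulfonyl}-1,3-benzothiazole | O=S(=O)(CC/C=C/C#C[Si](C(C)C)(C(C)C)C(C)C)c1nc2ccccc2s1
F2 | step 14 | C7 hemiketal adduct of F1 and 10 (C6/C7 epimer mixture) | OC1(C(C/C=C/C#C[Si](C(C)C)(C(C)C)C(C)C)S(=O)(=O)c2nc3ccccc3s2)C[C@@H](O[Si](C)(C)C(C)(C)C)[C@H](O[Si](C)(C)C(C)(C)C)/C=C\[C@@H](CC)O1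
F3 | step 15 | (7R,9R,10R,13R)-C6 ketone | CC(C)[Si](C(C)C)(C(C)C)C#C/C=C/CC(=O)[C@H]1C[C@@H](O[Si](C)(C)C(C)(C)C)[C@H](O[Si](C)(C)C(C)(C)C)/C=C\[C@@H](CC)O1
F4 | step 8 | acyclic (Z)-enol ether from 9 and 16 | C=C[C@@H](CC)O/C(=C\C/C=C/C#C[Si](C(C)C)(C(C)C)C(C)C)C[C@@H](O[Si](C)(C)C(C)(C)C)[C@H](O[Si](C)(C)C(C)(C)C)C=C
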